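**Plan**
Ring locants follow the target name: C1 (O-angeloyl), C2 (side chain), C3 (CH2), C4 (CHOH), C5 (CHMe), C6 (CH2); side chain C1'–C7'. Retrosynthetic cuts, in order: the angelate ester at C1–O; the ring bond C3–C4; the C1–C6 bond (fragment union); in the side-chain fragment, C2–C3 (C3 from formaldehyde) and C4'–C5' (acyl–alkenyl).
Forward: enal 8 (from a 3-methylglutarate hemiester) and a Grignard reagent from (R)-3-bromo-2-methylpropanol are joined at C1–C6 and oxidised to the open-chain keto aldehyde 13. A SmI2 reductive cyclisation then closes the only ring at C3–C4; inversion at C4, ketone reduction, angeloylation and deprotection finish the route.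
Enabling feature: the cyclohexane is oxygenated at C1 and C4, and C3 is a CH2 that lies β to C1 and is bonded to C4. C1(=O)–C2–C3–C4(OH) is therefore a γ-hydroxy ketone whose C3–C4 bond joins a formyl carbon to the β-carbon of an α-methylene ketone.
Stereochemistry: C2' from the hemiester; C4' by CBS reduction; C5 from the bromo alcohol; C4 set trans to C5 in the ring closure, then inverted by Mitsunobu; C2 by equilibration to the all-equatorial ketone; C1 by axial hydride attack; the Z-ester from angelic acid.

Key step: step 10

Remark: hemiester 1 is taken as commercial (it is also accessible by esterase desymmetrisation of dimethyl 3-methylglutarate); CIP descriptors change in places (e.g. 1 → 2, 11 → 12) without any change of geometry.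

Step 1
Reactants: 1 methyl hydrogen (R)-3-methylglutarate
Product: 3 methyl (3R)-3,7-dimethyl-5-oxooct-6-enoate, via acid chloride 2 (not isolated)
Conditions: (COCl)2, DMF (cat.), CH2Cl2, 0 → 23 °C; evaporate; then Me2C=CHMgBr (1.05 equiv), CuI (5 mol %), THF, −78 °C
Reagents that add atoms: oxalyl chloride ClC(=O)C(=O)Cl (chlorine of 2 only); 2-methylprop-1-en-1-ylmagnesium bromide CC(C)=C[Mg]Br
Why: Copper(I)-catalysed acylation of an alkenyl Grignard reagent by an acid chloride (ketone synthesis) should be much faster at −78 °C than attack on the methyl ester or conjugate addition to the β,β-disubstituted enone formed, and the methyl-bearing stereocentre is not involved.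

Step 2
Reactants: 3 methyl (3R)-3,7-dimethyl-5-oxooct-6-enoate
Product: 4 methyl (3R,5R)-5-hydroxy-3,7-dimethyloct-6-enoate
Conditions: (S)-2-methyl-CBS-oxazaborolidine (0.2 equiv), catecholborane (1.5 equiv), toluene, −78 °C; pH 7 work-up
Reagents that add atoms: none
Why: Corey–Bakshi–Shibata reduction in which the 2-methylprop-1-enyl group acts as the large substituent, so the (S)-catalyst should give the (5R)-allylic alcohol under reagent control, while catecholborane at −78 °C spares the ester and the trisubstituted alkene (any δ-lactone formed from 4 converges in step 3).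

Step 3
Reactants: 4 methyl (3R,5R)-5-hydroxy-3,7-dimethyloct-6-enoate
Product: 5 (3R,5R)-5-hydroxy-N-methoxy-N,3,7-trimethyloct-6-enamide
Conditions: MeNH(OMe)·HCl (3 equiv), i-PrMgCl (6 equiv), THF, −20 → 0 °C
Reagents that add atoms: N,O-dimethylhydroxylamine hydrochloride CNOC.Cl
Why: Weinreb amidation of the ester (or of the derived δ-lactone) by the chloromagnesium amide, with the free hydroxyl carried as its magnesium alkoxide.

Step 4
Reactants: 5 (3R,5R)-5-hydroxy-N-methoxy-N,3,7-trimethyloct-6-enamide
Product: 6 (4R,6R)-8-[methoxy(methyl)amino]-2,6-dimethyl-8-oxooct-2-en-4-yl acetate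
Conditions: Ac2O, pyridine, DMAP (cat.), CH2Cl2, 0 → 23 °C
Reagents that add atoms: acetic anhydride CC(=O)OC(C)=O
Why: Standard DMAP-catalysed acetylation of the only hydroxyl group, done at once so that the δ-hydroxy amide cannot lactonise.

Step 5
Reactants: 6 (4R,6R)-8-[methoxy(methyl)amino]-2,6-dimethyl-8-oxooct-2-en-4-yl acetate
Product: 7 (4R,6R)-2,6-dimethyl-8-oxooct-2-en-4-yl acetate
Conditions: Cp2Zr(H)Cl (1.5 equiv), THF, 23 °C, 20 min
Reagents that add atoms: none
Why: Schwartz reagent reduces the tertiary (Weinreb) amide to the aldehyde through a zirconated hemiaminal and should not touch the acetate, which DIBAL would cleave, or the trisubstituted alkene.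

Step 6
Reactants: 7 (4R,6R)-2,6-dimethyl-8-oxooct-2-en-4-yl acetate
Product: 8 (4R,6R)-2,6-dimethyl-7-methylidene-8-oxooct-2-en-4-yl acetate
Conditions: 37 % aq. CH2O (1.2 equiv), pyrrolidine (10 mol %), EtCO2H (10 mol %), i-PrOH, 45 °C
Reagents that add atoms: formaldehyde C=O
Why: Amine-catalysed α-methylenation of an aldehyde (Mannich condensation with formaldehyde, then elimination) at the only enolisable α-CH2, under mild conditions that should leave the remote acetate and the adjacent methyl-bearing stereocentre untouched.

Step 7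
Reactants: 9 (R)-3-bromo-2-methylpropan-1-ol
Product: 10 [(2R)-3-bromo-2-methylpropoxy]triethylsilane
Conditions: TESCl, imidazole, CH2Cl2, 0 °C
Reagents that add atoms: chlorotriethylsilane CC[Si](Cl)(CC)CC
Why: Routine silylation of a primary alcohol, giving a bromide that forms a stable Grignard reagent.

Step 8
Reactants: 10 [(2R)-3-bromo-2-methylpropoxy]triethylsilane; 8 (4R,6R)-2,6-dimethyl-7-methylidene-8-oxooct-2-en-4-yl acetate
Product: 12 (4R,6R,10S)-8-hydroxy-2,6,10-trimethyl-7-methylidene-11-[(triethylsilyl)oxy]undec-2-en-4-yl acetate (both C8 epimers), via Grignard reagent 11 (not isolated)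
Conditions: Mg, BrCH2CH2Br (cat.), THF, 40 °C; then 8, THF, −78 °C; aq. NH4Cl
Reagents that add atoms: magnesium [Mg] (retained only in intermediate 11)
Why: Grignard 1,2-addition to the α-branched enal should be far faster at −78 °C than attack on the acetate or 1,4-addition; the new carbinol centre forms without control and is removed by the oxidation in step 9.

Step 9
Reactants: 12 (4R,6R,10S)-8-hydroxy-2,6,10-trimethyl-7-methylidene-11-[(triethylsilyl)oxy]undec-2-en-4-yl acetate
Product: 13 (4R,6R,10S)-2,6,10-trimethyl-7-methylidene-8,11-dioxoundec-2-en-4-yl acetate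
Conditions: (COCl)2 (6 equiv), DMSO (12 equiv), CH2Cl2, −78 → −30 °C; i-Pr2NEt, −78 → 0 °C; pH 7 buffer
Reagents that add atoms: none
Why: Swern oxidation with excess activated DMSO oxidises the secondary allylic alcohol to the α-methylene ketone and in the same operation converts the primary triethylsilyl ether into the aldehyde (oxidative cleavage of primary TES ethers); the hindered base and cold quench guard the α-methyl aldehyde against epimerisation.

Step 10
Reactants: 13 (4R,6R,10S)-2,6,10-trimethyl-7-methylidene-8,11-dioxoundec-2-en-4-yl acetate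
Product: 15 (4R,6R)-6-[(1S,4S,5S)-5-hydroxy-4-methyl-2-oxocyclohexyl]-2-methylhept-2-en-4-yl acetate, via samarium enolate 14 (not isolated)
Conditions: SmI2 (2.4 equiv), HMPA (10 equiv), THF, −78 °C, slow addition of 13 (0.01 M final); aq. NH4Cl; then DBU (0.2 equiv), CH2Cl2, 23 °C
Reagents that add atoms: samarium(II) iodide I[Sm]I (Sm and I retained only in intermediate 14)
Why: Proposed new method: SmI2–HMPA reduces the aldehyde of 13 to a ketyl (or the enone to its radical anion), the formyl carbon C11 bonds to the unsubstituted methylidene carbon, the β-terminus of the α-methylene ketone, and a second electron gives samarium enolate 14, which is protonated on work-up; the closest known reaction type is the SmI2 ketyl–olefin (carbonyl–enone/enoate) reductive cyclisation, established for exo and 8-endo closures and extended here to a closure in which the acceptor carbonyl lies inside the new ring. The cyclohexane closes in the 6-endo-trig mode, because the radical (or anion) is polarity-matched with the terminal CH2 and the 5-exo alternative would have to attack the fully substituted α-carbon. The new carbinol centre is controlled by the adjacent methyl-bearing stereocentre: in the chair-like transition state the methyl group is equatorial and the bulky O–Sm(HMPA)n group takes the pseudo-equatorial position anti to the enone, which should give the trans (equatorial) alcohol that step 11 inverts. The second new centre, the ketone α-carbon carrying the side chain, is formed on protonation of 14 and is brought under thermodynamic control by DBU, since in 15 every ring substituent can then be equatorial. The step needs chemoselectivity for intramolecular C–C bond formation over pinacol coupling, plain conjugate reduction and dimerisation, which the six-membered geometry, high dilution and inverse addition should secure, and the allylic acetate is not reduced by SmI2 in the absence of palladium.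

Step 11
Reactants: 15 (4R,6R)-6-[(1S,4S,5S)-5-hydroxy-4-methyl-2-oxocyclohexyl]-2-methylhept-2-en-4-yl acetate
Product: 16 (1R,2S,5S)-5-[(2R,4R)-4-(acetyloxy)-6-methylhept-5-en-2-yl]-2-methyl-4-oxocyclohexyl chloroacetate
Conditions: ClCH2CO2H (3 equiv), PPh3 (3 equiv), DIAD (3 equiv), toluene, 0 → 23 °C
Reagents that add atoms: chloroacetic acid OC(=O)CCl
Why: Mitsunobu reaction with the acidic chloroacetic acid inverts the hindered equatorial alcohol by SN2 displacement of the oxyphosphonium ion to give the axial ester cis to the neighbouring methyl group (target configuration at C4), and protects this oxygen with a group removable beside acetate and angelate; no base is used before step 12, so the ketone α-centre is not disturbed.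

Step 12
Reactants: 16 (1R,2S,5S)-5-[(2R,4R)-4-(acetyloxy)-6-methylhept-5-en-2-yl]-2-methyl-4-oxocyclohexyl chloroacetate
Product: 17 (1R,2S,4R,5S)-5-[(2R,4R)-4-(acetyloxy)-6-methylhept-5-en-2-yl]-4-hydroxy-2-methylcyclohexyl chloroacetate
Conditions: NaBH4, CeCl3·7H2O, MeOH, −78 °C
Reagents that add atoms: none
Why: Luche reduction: the small cerium-activated borohydride should attack the ketone along the axial trajectory, on the face opposite the axial chloroacetate, to give the equatorial alcohol trans to the equatorial side chain, and at −78 °C it should not cleave the acetate or the chloroacetate.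

Step 13
Reactants: 17 (1R,2S,4R,5S)-5-[(2R,4R)-4-(acetyloxy)-6-methylhept-5-en-2-yl]-4-hydroxy-2-methylcyclohexyl chloroacetate
Product: 18 (1R,2S,4R,5S)-2-[(2R,4R)-4-(acetyloxy)-6-methylhept-5-en-2-yl]-4-[(chloroacetyl)oxy]-5-methylcyclohexyl (2Z)-2-methylbut-2-enoate
Conditions: angelic acid (3 equiv), 2,4,6-trichlorobenzoyl chloride (3 equiv), i-Pr2NEt (3.3 equiv), toluene, 23 °C; then 17, 75 °C
Reagents that add atoms: angelic acid [(2Z)-2-methylbut-2-enoic acid] C/C=C(/C)C(=O)O
Why: Yamaguchi esterification through the mixed 2,4,6-trichlorobenzoic anhydride of angelic acid, run without DMAP so that the Z-alkene is not isomerised to the tiglate and with non-nucleophilic i-Pr2NEt so that the chloroacetate is not N-alkylated; the alcohol attacks the less hindered angeloyl carbonyl.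

Step 14
Reactants: 18 (1R,2S,4R,5S)-2-[(2R,4R)-4-(acetyloxy)-6-methylhept-5-en-2-yl]-4-[(chloroacetyl)oxy]-5-methylcyclohexyl (2Z)-2-methylbut-2-enoate
Product: 19 (1R,2S,4R,5S)-2-[(2R,4R)-4-(acetyloxy)-6-methylhept-5-en-2-yl]-4-hydroxy-5-methylcyclohexyl (2Z)-2-methylbut-2-enoate (CNP0237033.1)
Conditions: thiourea (5 equiv), NaHCO3 (5 equiv), EtOH, 50 °C
Reagents that add atoms: none
Why: Thiourea S-alkylation of the chloroacetate followed by intramolecular N-acyl transfer releases the axial alcohol under near-neutral conditions that should leave the acetate, the angelate and its Z geometry intact.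

**Compound list**
1 | methyl hydrogen (R)-3-methylglutarate [(3R)-5-methoxy-3-methyl-5-oxopentanoic acid] | COC(=O)C[C@H](C)CC(=O)O | starting material
2 | methyl (3S)-5-chloro-3-methyl-5-oxopentanoate (acid chloride, formed in situ) | COC(=O)C[C@H](C)CC(=O)Cl | intermediate
3 | methyl (3R)-3,7-dimethyl-5-oxooct-6-enoate | COC(=O)C[C@H](C)CC(=O)C=C(C)C | intermediate
4 | methyl (3R,5R)-5-hydroxy-3,7-dimethyloct-6-enoate | COC(=O)C[C@H](C)C[C@@H](O)C=C(C)C | intermediate
5 | (3R,5R)-5-hydroxy-N-methoxy-N,3,7-trimethyloct-6-enamide | CON(C)C(=O)C[C@H](C)C[C@@H](O)C=C(C)C | intermediate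
6 | (4R,6R)-8-[methoxy(methyl)amino]-2,6-dimethyl-8-oxooct-2-en-4-yl acetate | CON(C)C(=O)C[C@H](C)C[C@@H](OC(C)=O)C=C(C)C | intermediate
7 | (4R,6R)-2,6-dimethyl-8-oxooct-2-en-4-yl acetate | O=CC[C@H](C)C[C@@H](OC(C)=O)C=C(C)C | intermediate
8 | (4R,6R)-2,6-dimethyl-7-methylidene-8-oxooct-2-en-4-yl acetate | O=CC(=C)[C@H](C)C[C@@H](OC(C)=O)C=C(C)C | intermediate
9 | (R)-3-bromo-2-methylpropan-1-ol | BrC[C@H](C)CO | starting material
10 | [(2R)-3-bromo-2-methylpropoxy]triethylsilane | BrC[C@H](C)CO[Si](CC)(CC)CC | intermediate
11 | {(2R)-2-methyl-3-[(triethylsilyl)oxy]propyl}magnesium bromide (formed in situ) | Br[Mg]C[C@H](C)CO[Si](CC)(CC)CC | intermediate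
12 | (4R,6R,10S)-8-hydroxy-2,6,10-trimethyl-7-methylidene-11-[(triethylsilyl)oxy]undec-2-en-4-yl acetate (both C8 epimers) | CC[Si](CC)(CC)OC[C@@H](C)CC(O)C(=C)[C@H](C)C[C@@H](OC(C)=O)C=C(C)C | intermediate
13 | (4R,6R,10S)-2,6,10-trimethyl-7-methylidene-8,11-dioxoundec-2-en-4-yl acetate | O=C[C@@H](C)CC(=O)C(=C)[C@H](C)C[C@@H](OC(C)=O)C=C(C)C | intermediate
14 | (4R,6R)-6-[(4S,5S)-2,5-bis(diiodosamariooxy)-4-methylcyclohex-1-en-1-yl]-2-methylhept-2-en-4-yl acetate (samarium enolate–alkoxide, formed in situ) | CC(C)=C[C@H](OC(C)=O)C[C@@H](C)C1=C(O[Sm](I)I)C[C@H](C)[C@@H](O[Sm](I)I)C1 | intermediate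
15 | (4R,6R)-6-[(1S,4S,5S)-5-hydroxy-4-methyl-2-oxocyclohexyl]-2-methylhept-2-en-4-yl acetate | O=C1C[C@H](C)[C@@H](O)C[C@H]1[C@H](C)C[C@H](C=C(C)C)OC(C)=O | intermediate
16 | (1R,2S,5S)-5-[(2R,4R)-4-(acetyloxy)-6-methylhept-5-en-2-yl]-2-methyl-4-oxocyclohexyl chloroacetate | O=C1C[C@H](C)[C@H](OC(=O)CCl)C[C@H]1[C@H](C)C[C@H](C=C(C)C)OC(C)=O | intermediate
17 | (1R,2S,4R,5S)-5-[(2R,4R)-4-(acetyloxy)-6-methylhept-5-en-2-yl]-4-hydroxy-2-methylcyclohexyl chloroacetate | O[C@@H]1C[C@H](C)[C@H](OC(=O)CCl)C[C@H]1[C@H](C)C[C@H](C=C(C)C)OC(C)=O | intermediate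
18 | (1R,2S,4R,5S)-2-[(2R,4R)-4-(acetyloxy)-6-methylhept-5-en-2-yl]-4-[(chloroacetyl)oxy]-5-methylcyclohexyl (2Z)-2-methylbut-2-enoate | C/C=C(/C)C(=O)O[C@@H]1C[C@H](C)[C@H](OC(=O)CCl)C[C@H]1[C@H](C)C[C@H](C=C(C)C)OC(C)=O | intermediate
19 | (1R,2S,4R,5S)-2-[(2R,4R)-4-(acetyloxy)-6-methylhept-5-en-2-yl]-4-hydroxy-5-methylcyclohexyl (2Z)-2-methylbut-2-enoate | C/C=C(/C)C(=O)O[C@@H]1C[C@H](C)[C@H](O)C[C@H]1[C@H](C)C[C@H](C=C(C)C)OC(C)=O | target

**Totals**
Total step count: 14. Longest linear sequence: 13 steps (steps 1–6 and 8–14).

**Steps most likely to fail**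

1. Step 10 (Proposed new method). What may go wrong: the enone C=C is simply reduced, the two carbonyl carbons couple to a 1,2-diol or between two molecules instead of closing the ring, or the facial selectivity at the new carbinol carbon is poor. Fallback with known chemistry, closing the same bond through an acyl radical at the ketone oxidation level: it sets out from 13. Tetrabutylammonium decatungstate (2 mol %) under 390 nm light in MeCN abstracts the formyl hydrogen, and the acyl radical adds to the same methylidene carbon (Giese-type radical hydroacylation of an enone, 6-endo). Hydrogen-atom return to the α-keto radical from the axial side should leave the side chain equatorial, giving (4R,6R)-2-methyl-6-[(1S,4S)-4-methyl-2,5-dioxocyclohexyl]hept-2-en-4-yl acetate F1. L-Selectride (1.0 equiv, THF, −78 °C) should reduce the less hindered ketone, the one next to the methyl-bearing carbon, from the equatorial side to the axial alcohol (4R,6R)-6-[(1S,4S,5R)-5-hydroxy-4-methyl-2-oxocyclohexyl]-2-methylhept-2-en-4-yl acetate F2. Chloroacetic anhydride and pyridine (CH2Cl2, 0 °C) then give 16, where the route is rejoined without the Mitsunobu step.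

2. Step 12. What may go wrong: poor facial selectivity of hydride attack on a ketone flanked by the branched equatorial side chain, so that equatorial attack gives the axial C1 alcohol. Fallback with enzyme control in place of substrate control: it sets out from 16. An NADPH-dependent ketoreductase (alcohol dehydrogenase class, chosen from a commercial panel for the (4R)-carbinol of 17) with i-PrOH cofactor recycling in pH 7 buffer/DMSO at 30 °C should give 17 directly; no new compound is formed (F0).

3. Step 13. What may go wrong: slow acylation of the hindered secondary alcohol accompanied by Z → E isomerisation of the angeloyl unit to the tiglate. Fallback that builds the Z-alkene on the substrate: it sets out from 17. Esterification with 2-[bis(2,2,2-trifluoroethoxy)phosphoryl]propanoic acid (EDC·HCl, DMAP cat., CH2Cl2, 0 °C) gives (1R,2S,4R,5S)-2-[(2R,4R)-4-(acetyloxy)-6-methylhept-5-en-2-yl]-4-[(chloroacetyl)oxy]-5-methylcyclohexyl 2-[bis(2,2,2-trifluoroethoxy)phosphoryl]propanoate F3. Still–Gennari olefination with acetaldehyde (KHMDS 1.0 equiv, 18-crown-6, THF, −78 °C) should then give the (Z)-2-methylbut-2-enoate 18, where the route is rejoined.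

Further compounds
F1 | step 10 | (4R,6R)-2-methyl-6-[(1S,4S)-4-methyl-2,5-dioxocyclohexyl]hept-2-en-4-yl acetate | O=C1C[C@H](C)C(=O)C[C@H]1[C@H](C)C[C@H](C=C(C)C)OC(C)=O
F2 | step 10 | (4R,6R)-6-[(1S,4S,5R)-5-hydroxy-4-methyl-2-oxocyclohexyl]-2-methylhept-2-en-4-yl acetate | O=C1C[C@H](C)[C@H](O)C[C@H]1[C@H](C)C[C@H](C=C(C)C)OC(C)=O
F0 | step 12 | none | none
F3 | step 13 | (1R,2S,4R,5S)-2-[(2R,4R)-4-(acetyloxy)-6-methylhept-5-en-2-yl]-4-[(chloroacetyl)oxy]-5-methylcyclohexyl 2-[bis(2,2,2-trifluoroethoxy)phosphoryl]propanoate | CC(C(=O)O[C@@H]1C[C@H](C)[C@H](OC(=O)CCl)C[C@H]1[C@H](C)C[C@H](C=C(C)C)OC(C)=O)P(=O)(OCC(F)(F)F)OCC(F)(F)F
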